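**Plan**

1. Retrosynthesis: the C40 chain is cut at C11=C12 and C11'=C12' (two Wittig reactions on 2,7-dimethylocta-2,4,6-trienedial), then at C6–C7 (Stille) and C6'–C7' (Sonogashira). Both end groups therefore come from one protected (3S,4S)-ring iodide and one commercial C6 enynol, used once as its alkenylstannane and once as the alkyne.
2. The ring is cut at C4–C5 and C1–C6 in a single palladium-catalysed [4+2] annulation of a (Z)-1-iodo-1,4-diene (C1–C4 and both C1 methyls) with 1-(trimethylsilyl)propyne (C5, C6 and the C5 methyl).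
3. Enabling feature: in each end ring the tetrasubstituted C5=C6 alkene lies between the allylic carbinol carbon C4 and the quaternary gem-dimethyl carbon C1, so it is a cis-dicarbofunctionalised alkyne. A C1 methyl is the retron of a β-hydrogen-free neopentylpalladium (hydride capture), and the trans-3,4-diol is the retron of the cis C3=C4 alkene of a cyclohexa-1,3-diene.
4. Forward order: iododiene, annulation to the silyl diene, epoxidation, hydrolytic opening, silylation, iododesilylation; then Stille coupling (ring A, the C7=C8 side) and Sonogashira coupling (ring B, the C7'≡C8' side), two phosphonium salts, C25 aldehyde, C40 polyene, desilylation. The iodide, the SiMe3 group and the extra C3=C4 unsaturation are helpers that are consumed on the way.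
5. Stereochemistry: C3 and C3' come from a catalyst-controlled epoxidation of the cis C3=C4 alkene, C4 and C4' from anti opening of that epoxide at the allylic carbon. Alkene geometries come from syn-hydrostannation, stereoretentive couplings and thermal equilibration of the two Wittig-formed bonds.

Key step: step 4

Remark on the chemistry: locants follow carotenoid numbering (C1 gem-dimethyl carbon, C2 methylene, C3 and C4 carbinol carbons, C5 methyl-bearing and C6 chain-bearing alkene carbons; primed locants for ring B), and the facial sense of the (R,R)-manganese salen catalyst in step 5 is assumed from its behaviour with conjugated cis-disubstituted cycloalkenes; should it prove opposite, the (S,S)-catalyst would be used.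

**Route**

Step 1
Reactants: 1 ethyl (2Z)-3-iodoprop-2-enoate
Product: 2 (2Z)-3-iodoprop-2-en-1-ol
Conditions: i-Bu2AlH (2.2 equiv), CH2Cl2, −78 to 0 °C
Reagents that add atoms: none
Why: Aluminium hydride 1,2-reduction of the conjugated ester at low temperature should stop at the allylic alcohol and keep the Z iodoalkene (ester reduction with i-Bu2AlH).

Step 2
Reactants: 2 (2Z)-3-iodoprop-2-en-1-ol
Product: 3 (1Z)-3-bromo-1-iodoprop-1-ene
Conditions: CBr4, PPh3, CH2Cl2, 0 °C
Reagents that add atoms: carbon tetrabromide, BrC(Br)(Br)Br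
Why: Appel reaction, in which the oxyphosphonium leaving group is displaced by bromide at the primary allylic carbon without touching the alkenyl iodide or its geometry.

Step 3
Reactants: 3 (1Z)-3-bromo-1-iodoprop-1-ene; 4 isopropenylmagnesium bromide
Product: 5 (1Z)-1-iodo-4-methylpenta-1,4-diene
Conditions: CuBr·SMe2 (5 mol%), THF, −30 to 0 °C
Reagents that add atoms: none
Why: Copper-catalysed Grignard cross-coupling at the allylic bromide (SN2; attack at the iodine-bearing γ-carbon is disfavoured and the alkenyl iodide does not exchange at this temperature) should give the skipped iododiene that carries C1–C4 and the latent second C1 methyl.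

Step 4
Reactants: 5 (1Z)-1-iodo-4-methylpenta-1,4-diene; 6 trimethyl(prop-1-yn-1-yl)silane
Product: 7 trimethyl(2,6,6-trimethylcyclohexa-1,3-dien-1-yl)silane
Conditions: Pd(OAc)2 (5 mol%), PPh3 (10 mol%), HCO2Na (1.5 equiv), n-Bu4NCl (1 equiv), 6 (2.5 equiv), DMF, 80 °C, sealed vessel
Reagents that add atoms: none
Why: Proposed new method: zerovalent palladium inserts into the C–I bond of 5 with retention, the Z-alkenylpalladium iodide adds syn across 6 so that C4 bonds to the methyl-bearing alkyne carbon C5 and palladium sits on the silyl-bearing C6, the dienylpalladium then inserts the pendant 1,1-disubstituted alkene (C6–C1 bond, quaternary carbon), and the β-hydrogen-free neopentyl-type alkylpalladium is reduced by formate (decarboxylation, then C–H reductive elimination), which turns the former =CH2 into the second C1 methyl group. The closest known reaction types are the Larock carboannulation of internal alkynes by aryl or alkenyl iodides and the formate-terminated reductive Heck cyclisation that builds quaternary carbons; their merger into a [4+2] annulation of a 1-iodo-1,4-diene with an alkyne has not been shown. The six-membered end ring closes by 6-exo-trig carbopalladation (a 4-exo closure before alkyne insertion is not viable, so the alkyne must enter first). No stereocenter is formed, since C1 becomes a gem-dimethyl carbon; the step instead delivers the cis C3=C4 alkene on which steps 5 and 6 set C3 and C4. The step needs regioselective alkyne insertion, secured by SiMe3 (palladium ends next to silicon, as in annulations of silylalkynes), and ring closure ahead of hydride capture, secured by the Z geometry that holds the alkene beside palladium and by the low solubility of HCO2Na in DMF.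

Step 5
Reactants: 7 trimethyl(2,6,6-trimethylcyclohexa-1,3-dien-1-yl)silane
Product: 8 trimethyl[(1R,6S)-2,4,4-trimethyl-7-oxabicyclo[4.1.0]hept-2-en-3-yl]silane (the 3S,4R-epoxide of 7)
Conditions: (R,R)-N,N'-bis(3,5-di-tert-butylsalicylidene)-1,2-cyclohexanediaminomanganese chloride (5 mol%), 4-phenylpyridine N-oxide (0.2 equiv), NaOCl (aq, pH 11.3), CH2Cl2, 0 °C
Reagents that add atoms: sodium hypochlorite, [Na+].[O-]Cl
Why: Jacobsen–Katsuki epoxidation, in which the oxomanganese salen species attacks the electron-rich, conjugated cis-disubstituted C3=C4 alkene in preference to the crowded tetrasubstituted C5=C6 vinylsilane, and the (R,R)-ligand, which steers side-on approach of a cis-alkene bearing one conjugating substituent, should deliver oxygen to the face that makes C3 S and C4 R.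

Step 6
Reactants: 8 trimethyl[(1R,6S)-2,4,4-trimethyl-7-oxabicyclo[4.1.0]hept-2-en-3-yl]silane
Product: 9 (1S,2S)-3,5,5-trimethyl-4-(trimethylsilyl)cyclohex-3-ene-1,2-diol
Conditions: HClO4 (0.05 M), THF/H2O (3:1), 0 °C
Reagents that add atoms: water, O
Why: Acid-catalysed hydrolytic opening of the vinyl epoxide, in which water attacks only the allylic C4 (its C–O bond is weakened by the C5=C6 π bond) from the side opposite the leaving oxygen (borderline SN2), so C4 is inverted to S while C3 keeps its S configuration, giving the trans-diol.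

Step 7
Reactants: 9 (1S,2S)-3,5,5-trimethyl-4-(trimethylsilyl)cyclohex-3-ene-1,2-diol
Product: 10 [(1S,2S)-3,5,5-trimethyl-4-(trimethylsilyl)cyclohex-3-ene-1,2-diyl]bis(oxy)bis(tert-butyldimethylsilane)
Conditions: TBSOTf (2.5 equiv), 2,6-lutidine (4 equiv), CH2Cl2, −78 to 0 °C
Reagents that add atoms: tert-butyldimethylsilyl trifluoromethanesulfonate, CC(C)(C)[Si](C)(C)OS(=O)(=O)C(F)(F)F
Why: Silyl triflate/hindered base silylation protects both hindered secondary alcohols as fluoride-labile ethers that survive all later basic, organometallic and mildly acidic steps.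

Step 8
Reactants: 10 [(1S,2S)-3,5,5-trimethyl-4-(trimethylsilyl)cyclohex-3-ene-1,2-diyl]bis(oxy)bis(tert-butyldimethylsilane)
Product: 11 [(1S,2S)-4-iodo-3,5,5-trimethylcyclohex-3-ene-1,2-diyl]bis(oxy)bis(tert-butyldimethylsilane)
Conditions: N-iodosuccinimide (1.3 equiv), 2,6-lutidine (0.3 equiv), (CF3)2CHOH, 0 °C
Reagents that add atoms: N-iodosuccinimide, O=C1CCC(=O)N1I
Why: Ipso-iododesilylation of the vinylsilane (electrophilic attack of iodonium at the silicon-bearing C6, β-silyl cation, loss of silicon with retention) in the ionising solvent converts the regiocontrol group of step 4 into the cross-coupling handle.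

Step 9
Reactants: 12 (2E)-3-methylpent-2-en-4-yn-1-ol
Product: 13 (2E,4E)-3-methyl-5-(tributylstannyl)penta-2,4-dien-1-ol
Conditions: Bu3SnH (1.1 equiv), PdCl2(PPh3)2 (2 mol%), THF, 0 °C
Reagents that add atoms: tributyltin hydride, CCCC[SnH](CCCC)CCCC
Why: Palladium-catalysed hydrostannation of the terminal alkyne is a syn addition that places tin on the terminal carbon, so the alkene that becomes C7=C8 is E and the existing E alkene is untouched.

Step 10
Reactants: 11 [(1S,2S)-4-iodo-3,5,5-trimethylcyclohex-3-ene-1,2-diyl]bis(oxy)bis(tert-butyldimethylsilane); 13 (2E,4E)-3-methyl-5-(tributylstannyl)penta-2,4-dien-1-ol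
Product: 14 (2E,4E)-5-[(3S,4S)-3,4-bis(tert-butyldimethylsilyloxy)-2,6,6-trimethylcyclohex-1-en-1-yl]-3-methylpenta-2,4-dien-1-ol
Conditions: Pd2(dba)3 (5 mol%), AsPh3 (40 mol%), CuI (20 mol%), N-methylpyrrolidone, 60 °C
Reagents that add atoms: none
Why: Copper-assisted Stille coupling joins C6 of the hindered alkenyl iodide to the stannylated terminus with retention at both partners, giving the E,E dienol of ring A.

Step 11
Reactants: 14 (2E,4E)-5-[(3S,4S)-3,4-bis(tert-butyldimethylsilyloxy)-2,6,6-trimethylcyclohex-1-en-1-yl]-3-methylpenta-2,4-dien-1-ol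
Product: 16 [(2E,4E)-5-[(3S,4S)-3,4-bis(tert-butyldimethylsilyloxy)-2,6,6-trimethylcyclohex-1-en-1-yl]-3-methylpenta-2,4-dien-1-yl]triphenylphosphonium bromide, via dienyl bromide 15 (not isolated)
Conditions: CBr4 (1.2 equiv), PPh3 (2.5 equiv), 2,6-lutidine (0.2 equiv), CH2Cl2, −20 °C to rt
Reagents that add atoms: carbon tetrabromide, BrC(Br)(Br)Br; triphenylphosphine, c1ccc(cc1)P(c1ccccc1)c1ccccc1
Why: Appel bromination of the primary dienylic alcohol followed in the same flask by SN2 quaternisation of the bromide with the excess PPh3 gives the Wittig salt under non-acidic conditions that spare the ionisable allylic C4 silyl ether.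

Step 12
Reactants: 11 [(1S,2S)-4-iodo-3,5,5-trimethylcyclohex-3-ene-1,2-diyl]bis(oxy)bis(tert-butyldimethylsilane); 12 (2E)-3-methylpent-2-en-4-yn-1-ol
Product: 17 (2E)-5-[(3S,4S)-3,4-bis(tert-butyldimethylsilyloxy)-2,6,6-trimethylcyclohex-1-en-1-yl]-3-methylpent-2-en-4-yn-1-ol
Conditions: Pd(PPh3)4 (5 mol%), CuI (10 mol%), i-Pr2NH, DMF, 50 °C
Reagents that add atoms: none
Why: Sonogashira coupling of the same iodide with the terminal alkyne forms the C6'–C7' bond and keeps the E enyne alkene, giving the ring B enynol.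

Step 13
Reactants: 17 (2E)-5-[(3S,4S)-3,4-bis(tert-butyldimethylsilyloxy)-2,6,6-trimethylcyclohex-1-en-1-yl]-3-methylpent-2-en-4-yn-1-ol
Product: 19 [(2E)-5-[(3S,4S)-3,4-bis(tert-butyldimethylsilyloxy)-2,6,6-trimethylcyclohex-1-en-1-yl]-3-methylpent-2-en-4-yn-1-yl]triphenylphosphonium bromide, via enynyl bromide 18 (not isolated)
Conditions: CBr4 (1.2 equiv), PPh3 (2.5 equiv), 2,6-lutidine (0.2 equiv), CH2Cl2, −20 °C to rt
Reagents that add atoms: carbon tetrabromide, BrC(Br)(Br)Br; triphenylphosphine, c1ccc(cc1)P(c1ccccc1)c1ccccc1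
Why: Appel bromination and in-flask SN2 quaternisation, as in step 11, give the acetylenic Wittig salt without acid.

Step 14
Reactants: 16 the ring A phosphonium bromide; 20 (2E,4E,6E)-2,7-dimethylocta-2,4,6-trienedial
Product: 22 (2E,4E,6E,8E,10E,12E)-13-[(3S,4S)-3,4-bis(tert-butyldimethylsilyloxy)-2,6,6-trimethylcyclohex-1-en-1-yl]-2,7,11-trimethyltrideca-2,4,6,8,10,12-hexaenal, via phosphorus ylide 21 (not isolated)
Conditions: NaOMe (1.1 equiv), 20 (3 equiv), MeOH/CH2Cl2, 0 °C to rt; then heptane, 80 °C, dark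
Reagents that add atoms: none
Why: Wittig olefination of the semi-stabilised allylic ylide with one formyl group of the dialdehyde (used in excess to suppress double olefination) forms C11=C12, and mild heating should equilibrate the sterically hindered 11-cis portion to the E isomer.

Step 15
Reactants: 22 the C25 aldehyde; 19 the ring B phosphonium bromide
Product: 24 (all-E,3S,4S,3'S,4'S)-3,4,3',4'-tetrakis(tert-butyldimethylsilyloxy)-7',8'-didehydro-β,β-carotene, via phosphorus ylide 23 (not isolated)
Conditions: NaOMe (1.2 equiv), MeOH/CH2Cl2, 0 °C to rt; then heptane, 80 °C, dark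
Reagents that add atoms: none
Why: The second Wittig olefination forms C11'=C12' and completes the C40 skeleton; thermal rather than iodine-catalysed equilibration is chosen so that the hindered 11'-cis bond turns to E while the 9'E enyne alkene is left alone.

Step 16
Reactants: 24 the tetrakis(silyl ether)
Product: 25 (all-E,3S,4S,3'S,4'S)-7',8'-didehydro-β,β-carotene-3,4,3',4'-tetrol (target)
Conditions: Bu4NF (8 equiv), THF, rt, dark, argon
Reagents that add atoms: none
Why: Fluoride-induced cleavage of the four silyl ethers under non-acidic conditions should release the tetrol without ionising the allylic C4 and C4' alcohols or isomerising the polyene.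

**Compound list**

1 | ethyl (2Z)-3-iodoprop-2-enoate | CCOC(=O)/C=C\I | starting material
2 | (2Z)-3-iodoprop-2-en-1-ol | OC/C=C\I | intermediate
3 | (1Z)-3-bromo-1-iodoprop-1-ene | BrC/C=C\I | intermediate
4 | isopropenylmagnesium bromide (prop-1-en-2-ylmagnesium bromide) | CC(=C)[Mg]Br | starting material
5 | (1Z)-1-iodo-4-methylpenta-1,4-diene | CC(=C)C/C=C\I | intermediate
6 | trimethyl(prop-1-yn-1-yl)silane | CC#C[Si](C)(C)C | starting material
7 | trimethyl(2,6,6-trimethylcyclohexa-1,3-dien-1-yl)silane | C[Si](C)(C)C1=C(C)C=CCC1(C)C | intermediate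
8 | trimethyl[(1R,6S)-2,4,4-trimethyl-7-oxabicyclo[4.1.0]hept-2-en-3-yl]silane | C[Si](C)(C)C1=C(C)[C@H]2O[C@H]2CC1(C)C | intermediate
9 | (1S,2S)-3,5,5-trimethyl-4-(trimethylsilyl)cyclohex-3-ene-1,2-diol | C[Si](C)(C)C1=C(C)[C@H](O)[C@@H](O)CC1(C)C | intermediate
10 | [(1S,2S)-3,5,5-trimethyl-4-(trimethylsilyl)cyclohex-3-ene-1,2-diyl]bis(oxy)bis(tert-butyldimethylsilane) | C[Si](C)(C)C1=C(C)[C@H](O[Si](C)(C)C(C)(C)C)[C@@H](O[Si](C)(C)C(C)(C)C)CC1(C)C | intermediate
11 | [(1S,2S)-4-iodo-3,5,5-trimethylcyclohex-3-ene-1,2-diyl]bis(oxy)bis(tert-butyldimethylsilane) | IC1=C(C)[C@H](O[Si](C)(C)C(C)(C)C)[C@@H](O[Si](C)(C)C(C)(C)C)CC1(C)C | intermediate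
12 | (2E)-3-methylpent-2-en-4-yn-1-ol | C#C/C(C)=C/CO | starting material
13 | (2E,4E)-3-methyl-5-(tributylstannyl)penta-2,4-dien-1-ol | CCCC[Sn](CCCC)(CCCC)/C=C/C(C)=C/CO | intermediate
14 | (2E,4E)-5-[(3S,4S)-3,4-bis(tert-butyldimethylsilyloxy)-2,6,6-trimethylcyclohex-1-en-1-yl]-3-methylpenta-2,4-dien-1-ol | OC/C=C(C)/C=C/C1=C(C)[C@H](O[Si](C)(C)C(C)(C)C)[C@@H](O[Si](C)(C)C(C)(C)C)CC1(C)C | intermediate
15 | (3S,4S)-1-[(1E,3E)-5-bromo-3-methylpenta-1,3-dien-1-yl]-3,4-bis(tert-butyldimethylsilyloxy)-2,6,6-trimethylcyclohex-1-ene | BrC/C=C(C)/C=C/C1=C(C)[C@H](O[Si](C)(C)C(C)(C)C)[C@@H](O[Si](C)(C)C(C)(C)C)CC1(C)C | intermediate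
16 | [(2E,4E)-5-[(3S,4S)-3,4-bis(tert-butyldimethylsilyloxy)-2,6,6-trimethylcyclohex-1-en-1-yl]-3-methylpenta-2,4-dien-1-yl]triphenylphosphonium bromide | [Br-].c1ccc(cc1)[P+](c1ccccc1)(c1ccccc1)C/C=C(C)/C=C/C1=C(C)[C@H](O[Si](C)(C)C(C)(C)C)[C@@H](O[Si](C)(C)C(C)(C)C)CC1(C)C | intermediate
17 | (2E)-5-[(3S,4S)-3,4-bis(tert-butyldimethylsilyloxy)-2,6,6-trimethylcyclohex-1-en-1-yl]-3-methylpent-2-en-4-yn-1-ol | OC/C=C(C)/C#CC1=C(C)[C@H](O[Si](C)(C)C(C)(C)C)[C@@H](O[Si](C)(C)C(C)(C)C)CC1(C)C | intermediate
18 | (3S,4S)-1-[(3E)-5-bromo-3-methylpent-3-en-1-yn-1-yl]-3,4-bis(tert-butyldimethylsilyloxy)-2,6,6-trimethylcyclohex-1-ene | BrC/C=C(C)/C#CC1=C(C)[C@H](O[Si](C)(C)C(C)(C)C)[C@@H](O[Si](C)(C)C(C)(C)C)CC1(C)C | intermediate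
19 | [(2E)-5-[(3S,4S)-3,4-bis(tert-butyldimethylsilyloxy)-2,6,6-trimethylcyclohex-1-en-1-yl]-3-methylpent-2-en-4-yn-1-yl]triphenylphosphonium bromide | [Br-].c1ccc(cc1)[P+](c1ccccc1)(c1ccccc1)C/C=C(C)/C#CC1=C(C)[C@H](O[Si](C)(C)C(C)(C)C)[C@@H](O[Si](C)(C)C(C)(C)C)CC1(C)C | intermediate
20 | (2E,4E,6E)-2,7-dimethylocta-2,4,6-trienedial | O=C/C(C)=C/C=C/C=C(C)/C=O | starting material
21 | ylide of 16, (2E,4E)-5-[(3S,4S)-3,4-bis(tert-butyldimethylsilyloxy)-2,6,6-trimethylcyclohex-1-en-1-yl]-3-methyl-1-(triphenylphosphonio)penta-2,4-dien-1-ide | c1ccc(cc1)[P+](c1ccccc1)(c1ccccc1)[CH-]/C=C(C)/C=C/C1=C(C)[C@H](O[Si](C)(C)C(C)(C)C)[C@@H](O[Si](C)(C)C(C)(C)C)CC1(C)C | intermediate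
22 | (2E,4E,6E,8E,10E,12E)-13-[(3S,4S)-3,4-bis(tert-butyldimethylsilyloxy)-2,6,6-trimethylcyclohex-1-en-1-yl]-2,7,11-trimethyltrideca-2,4,6,8,10,12-hexaenal | O=C/C(C)=C/C=C/C=C(C)/C=C/C=C(C)/C=C/C1=C(C)[C@H](O[Si](C)(C)C(C)(C)C)[C@@H](O[Si](C)(C)C(C)(C)C)CC1(C)C | intermediate
23 | ylide of 19, (2E)-5-[(3S,4S)-3,4-bis(tert-butyldimethylsilyloxy)-2,6,6-trimethylcyclohex-1-en-1-yl]-3-methyl-1-(triphenylphosphonio)pent-2-en-4-yn-1-ide | c1ccc(cc1)[P+](c1ccccc1)(c1ccccc1)[CH-]/C=C(C)/C#CC1=C(C)[C@H](O[Si](C)(C)C(C)(C)C)[C@@H](O[Si](C)(C)C(C)(C)C)CC1(C)C | intermediate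
24 | (all-E,3S,4S,3'S,4'S)-3,4,3',4'-tetrakis(tert-butyldimethylsilyloxy)-7',8'-didehydro-β,β-carotene | CC1=C(C#C/C(C)=C/C=C/C(C)=C/C=C/C=C(C)/C=C/C=C(C)/C=C/C2=C(C)[C@H](O[Si](C)(C)C(C)(C)C)[C@@H](O[Si](C)(C)C(C)(C)C)CC2(C)C)C(C)(C)C[C@H](O[Si](C)(C)C(C)(C)C)[C@H]1O[Si](C)(C)C(C)(C)C | intermediate
25 | (all-E,3S,4S,3'S,4'S)-7',8'-didehydro-β,β-carotene-3,4,3',4'-tetrol | CC1=C(C#C/C(C)=C/C=C/C(C)=C/C=C/C=C(C)/C=C/C=C(C)/C=C/C2=C(C)[C@H](O)[C@@H](O)CC2(C)C)C(C)(C)C[C@H](O)[C@H]1O | target

**Step count and risks**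

Total step count: 16. Longest linear sequence: 13 steps (steps 1–8, 10, 11, 14, 15, 16).

Steps most likely to fail:

1. Step 4 (proposed new method). What may go wrong: hydride transfer from formate to the alkenyl- or dienylpalladium before the ring has closed, which would give open-chain reduction products, or alkene migration by palladium hydride. Fallback with known chemistry, setting out from 6 and returning at 7: the two bonds are made in separate operations. Palladium-catalysed syn-hydrostannation of 6 (Bu3SnH, PdCl2(PPh3)2) should give (E)-trimethyl[2-(tributylstannyl)prop-1-en-1-yl]silane F1. Stille coupling (Pd2(dba)3, AsPh3, CuI) with (1Z)-1-iodo-4-methylpenta-1,3-diene F2, itself made from commercial 3-methylbut-2-enal by Stork–Zhao olefination with Ph3P=CHI, forms the C4–C5 bond in trimethyl[(1E,3Z)-2,6-dimethylhepta-1,3,5-trien-1-yl]silane F3. Heating F3 (toluene, 170 °C, sealed tube) should close the C1–C6 bond by thermal disrotatory 6π-electrocyclisation to trimethyl(2,6,6-trimethylcyclohexa-2,4-dien-1-yl)silane F4, which under the same conditions undergoes a [1,5]-hydrogen shift from C6 to C2 to give the more substituted diene 7.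

2. Step 6. What may go wrong: capture of a free allyl cation from the oxygen-bearing face, so that anti-selectivity is lost and the cis-diol forms. Fallback, setting out from 8 and returning at 9: the hydrolysis is run without regard to the C4 configuration and gives 9 together with its C4 epimer (1S,2R)-3,5,5-trimethyl-4-(trimethylsilyl)cyclohex-3-ene-1,2-diol F5. MnO2 (CH2Cl2) oxidises the allylic C4 alcohol of both to (6S)-6-hydroxy-2,4,4-trimethyl-3-(trimethylsilyl)cyclohex-2-en-1-one F6. Hydroxyl-directed reduction with Me4N[BH(OAc)3] (MeCN/AcOH, −20 °C) then delivers hydride to C4 from the face of the C3 oxygen and returns the trans-diol 9.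

3. Step 10. What may go wrong: slow oxidative addition and transmetalation at the doubly flanked C6–I bond, so that stannane homocoupling and protodestannylation take over. Fallback, setting out from 11 and returning at 14: olefination in place of cross-coupling. Iodine–lithium exchange (t-BuLi, THF, −78 °C) and trapping with DMF should give (3S,4S)-3,4-bis(tert-butyldimethylsilyloxy)-2,6,6-trimethylcyclohex-1-ene-1-carbaldehyde F7. Horner–Wadsworth–Emmons reaction with ethyl (2E)-4-(diethoxyphosphoryl)-3-methylbut-2-enoate (LiN(SiMe3)2, THF) gives ethyl (2E,4E)-5-[(3S,4S)-3,4-bis(tert-butyldimethylsilyloxy)-2,6,6-trimethylcyclohex-1-en-1-yl]-3-methylpenta-2,4-dienoate F8, and i-Bu2AlH reduction of F8 gives 14.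

**Further compounds**

F1 | step 4 | (E)-trimethyl[2-(tributylstannyl)prop-1-en-1-yl]silane | C[Si](C)(C)/C=C(C)/[Sn](CCCC)(CCCC)CCCC
F2 | step 4 | (1Z)-1-iodo-4-methylpenta-1,3-diene | CC(C)=C/C=C\I
F3 | step 4 | trimethyl[(1E,3Z)-2,6-dimethylhepta-1,3,5-trien-1-yl]silane | C[Si](C)(C)/C=C(C)/C=C\C=C(C)C
F4 | step 4 | trimethyl(2,6,6-trimethylcyclohexa-2,4-dien-1-yl)silane | C[Si](C)(C)C1C(C)=CC=CC1(C)C
F5 | step 6 | (1S,2R)-3,5,5-trimethyl-4-(trimethylsilyl)cyclohex-3-ene-1,2-diol | C[Si](C)(C)C1=C(C)[C@@H](O)[C@@H](O)CC1(C)C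
F6 | step 6 | (6S)-6-hydroxy-2,4,4-trimethyl-3-(trimethylsilyl)cyclohex-2-en-1-one | C[Si](C)(C)C1=C(C)C(=O)[C@@H](O)CC1(C)C
F7 | step 10 | (3S,4S)-3,4-bis(tert-butyldimethylsilyloxy)-2,6,6-trimethylcyclohex-1-ene-1-carbaldehyde | O=CC1=C(C)[C@H](O[Si](C)(C)C(C)(C)C)[C@@H](O[Si](C)(C)C(C)(C)C)CC1(C)C
F8 | step 10 | ethyl (2E,4E)-5-[(3S,4S)-3,4-bis(tert-butyldimethylsilyloxy)-2,6,6-trimethylcyclohex-1-en-1-yl]-3-methylpenta-2,4-dienoate | CCOC(=O)/C=C(C)/C=C/C1=C(C)[C@H](O[Si](C)(C)C(C)(C)C)[C@@H](O[Si](C)(C)C(C)(C)C)CC1(C)C
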